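Divide the rate at which the electrophile falls by the rate at which the nucleophile falls, and time drops out, whatever the rate constant is. If one nucleophile goes with each electrophile, that ratio is one, so the two lose equal amounts at every moment.

- gamma: electrophile 0.25 M; nucleophile 0.237 M; free base 0.75 M; the very flask that is asked about, followed so far
- flask: electrophile 0.25 M; nucleophile 0.237 M; free base 0.750 M; time 25 min

gamma run (percent of the electrophile charged)

| time / s | electrophile / % | target / % |
|---|---|---|
| 15.0 | 79.4 | 21.0 |
| 30.0 | 67.1 | 31.8 |
| 50.0 | 56.7 | 43.4 |
| 60.0 | 52.9 | 46.7 |
| 80.0 | 46.0 | 53.7 |
| 90.0 | 43.0 | 56.4 |
| 120 | 36.5 | 63.3 |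

(each reading ± 0.3 percentage points)

- the earlier runs were read with a standard deviation of 0.3 percentage points
- the earlier runs do not show how much of nucleophile is bound; that part of a forecast is a guess

The readings of the gamma run, which is this very flask followed for 120 s, do not show the nucleophile, so that one-to-one count stays our assumption, and they speak to the electrophile's side of it. At that last reading electrophile and target together make 99.8% of the electrophile charged, so up to then what left as electrophile stands as target, within the scatter of 0.3 percentage points. Since c(nucleophile) is charged below c(electrophile), the nucleophile is the limiting reagent. On that count this gives 94.8%, the target ceiling, the nucleophile charged over the electrophile charged, read in percent of the electrophile charged. That ceiling is our own reckoning and we commit to nothing finer.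

- part of the electrophile that has reacted at 25 min
- share of the unused nucleophile that is free and not bound as protonated nucleophile, at 25 min

The forecast gives 92.3% and 72%, and says of the second: “The free share is largely a guess.”

The flask gives 91.8%, against the forecast's 92.3%, and 77.1%, against its 72%.

    electrophile + acid set free → side product (k = 0.120 M⁻¹ s⁻¹)
    acid set free + free base ⇌ salt of the base (K = 600 M⁻¹, k = 3.00 M⁻¹ s⁻¹)
    electrophile + nucleophile ⇌ acid set free + target (K = 0.850, k = 0.0850 M⁻¹ s⁻¹)
    nucleophile + acid set free ⇌ protonated nucleophile, settled at all times (K = 440 M⁻¹)

At 25 min the flask holds 89.8% of target, 5 points under the ceiling of 94.8%. That gap is the nucleophile still unused, of which 77.1% is free and the rest stands as 0.00288 M of protonated nucleophile.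

In the neighbour charged with 0.62 M of electrophile, the same division gives a ceiling of 38.2%. The computed flask holds 38.1% of target at 25 min, while its electrophile used, 45.5%, stands above the ceiling, with 7.34% present as side product.

(The earlier runs and the new flask are calculated with made-up constants; noise was put on by code.)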